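The route rests on cutting the bond between aromatic carbon C7 of the 2,5-dihydro-1-benzoxepine and the ketone carbon of the 3-arylpropanoyl chain. C7 is the one carbon of the benzo ring that lies between two phenolic oxygens (O6 and O8). Carried as methoxymethyl (MOM) ethers, they direct n-BuLi to H7 by cooperative chelation, and the 7-lithio benzoxepine adds once to the Weinreb amide of MOM-protected dihydrocaffeic acid. One operation thus joins both halves and installs the ketone. The precursor, 6,8-bis(methoxymethoxy)-3-methyl-2,5-dihydro-1-benzoxepine, comes from phloroglucinol by aromatic Claisen rearrangement and ring-closing metathesis. One acid treatment finally frees all four phenols.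

Key step: step 8

Remark on the chemistry: the target has no stereocentre, and its only non-aromatic alkene (C3=C4) lies in the seven-membered ring, where no configurational alternative exists. No stereocontrol is therefore required. Phloroglucinol and 3-(3,4-dihydroxyphenyl)propanoic acid are taken as the commercial starting materials.

Step 1
Reactants: 1 phloroglucinol (benzene-1,3,5-triol)
Product: 2 3,5-bis(methoxymethoxy)phenol
Conditions: MOMCl (2.0 equiv), i-Pr2NEt, DMF, 0 °C to rt; chromatography
Reagents that add atoms: chloromethyl methyl ether (MOMCl), COCCl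
Why: Williamson-type O-alkylation with the hard α-chloro ether goes at oxygen, and since the three hydroxyls of 1 are equivalent the only issue is the degree of alkylation, which is set by the stoichiometry and settled by chromatography with recycling of the mono-ether.

Step 2
Reactants: 2 3,5-bis(methoxymethoxy)phenol
Product: 3 1,3-bis(methoxymethoxy)-5-(prop-2-en-1-yloxy)benzene
Conditions: allyl bromide, K2CO3, acetone, reflux
Reagents that add atoms: allyl bromide, C=CCBr
Why: Williamson ether synthesis on the single free phenol; the acetal ethers are stable to K2CO3.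

Step 3
Reactants: 3 1,3-bis(methoxymethoxy)-5-(prop-2-en-1-yloxy)benzene
Product: 5 3,5-bis(methoxymethoxy)-2-(prop-2-en-1-yl)phenol, via dienone tautomer 4 (not isolated)
Conditions: N,N-diethylaniline, 195 °C, argon
Reagents that add atoms: none
Why: Aromatic Claisen rearrangement ([3,3]-sigmatropic shift) through dienone 4, which tautomerises to the phenol; the two ortho positions of 3 are equivalent by symmetry, so a single regioisomer should form, and the amine solvent keeps the medium non-acidic for the MOM ethers.

Step 4
Reactants: 5 3,5-bis(methoxymethoxy)-2-(prop-2-en-1-yl)phenol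
Product: 6 1,5-bis(methoxymethoxy)-3-[(2-methylprop-2-en-1-yl)oxy]-2-(prop-2-en-1-yl)benzene
Conditions: 3-bromo-2-methylprop-1-ene, K2CO3, DMF, 50 °C
Reagents that add atoms: 3-bromo-2-methylprop-1-ene (methallyl bromide), CC(=C)CBr
Why: Williamson ether synthesis of the phenol with a reactive allylic bromide; nothing else in 5 is alkylated under carbonate conditions.

Step 5
Reactants: 6 1,5-bis(methoxymethoxy)-3-[(2-methylprop-2-en-1-yl)oxy]-2-(prop-2-en-1-yl)benzene
Product: 7 6,8-bis(methoxymethoxy)-3-methyl-2,5-dihydro-1-benzoxepine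
Conditions: second-generation Grubbs catalyst RuCl2(=CHPh)(PCy3)(H2IMes) (5 mol %), CH2Cl2 (0.01 M), 40 °C
Reagents that add atoms: none
Why: Ring-closing metathesis between the monosubstituted allyl alkene and the 1,1-disubstituted methallyl alkene closes the seven-membered ring with loss of ethene, a closure well precedented for 2,5-dihydro-1-benzoxepines; the ring enforces the alkene geometry.

Step 6
Reactants: 8 3-(3,4-dihydroxyphenyl)propanoic acid
Product: 10 3-(3,4-dihydroxyphenyl)-N-methoxy-N-methylpropanamide, via benzotriazolyl ester 9 (not isolated)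
Conditions: MeNH(OMe)·HCl, EDC·HCl, HOBt, N-methylmorpholine, DMF, 0 °C to rt, N2
Reagents that add atoms: N,O-dimethylhydroxylamine hydrochloride, CNOC.Cl
Why: Carbodiimide amide coupling through active ester 9; the amine is far more nucleophilic than the catechol hydroxyls, and any aryl ester formed is itself an acyl donor toward the amine.

Step 7
Reactants: 10 3-(3,4-dihydroxyphenyl)-N-methoxy-N-methylpropanamide
Product: 11 3-[3,4-bis(methoxymethoxy)phenyl]-N-methoxy-N-methylpropanamide
Conditions: MOMCl (2.5 equiv), i-Pr2NEt, CH2Cl2, 0 °C to rt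
Reagents that add atoms: chloromethyl methyl ether (MOMCl), COCCl
Why: Williamson-type acetal ether formation on both catechol hydroxyls; the Weinreb amide is inert to MOMCl and the hindered amine base.

Step 8
Reactants: 7 6,8-bis(methoxymethoxy)-3-methyl-2,5-dihydro-1-benzoxepine; 11 3-[3,4-bis(methoxymethoxy)phenyl]-N-methoxy-N-methylpropanamide
Product: 14 1-[6,8-bis(methoxymethoxy)-3-methyl-2,5-dihydro-1-benzoxepin-7-yl]-3-[3,4-bis(methoxymethoxy)phenyl]propan-1-one, via aryllithium 12 (not isolated), via lithium hemiaminal alkoxide 13 (not isolated)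
Conditions: 7 (1.2 equiv), n-BuLi (1.15 equiv), THF, −20 to 0 °C, 1 h; then 11 (1.0 equiv), −78 to 0 °C; sat. aq NH4Cl
Reagents that add atoms: none
Why: n-BuLi, pre-complexed by the two MOM ethers at O6 and O8, removes H7 (directed ortho-metalation by complex-induced proximity) to give the doubly chelated aryllithium 12, which adds to the amide carbonyl of 11 to give the N-methoxy-chelated lithium hemiaminal alkoxide 13; this survives until the aqueous quench and then collapses to ketone 14, so only one aryl group can add. The closest known reaction types are the cooperative directed ortho-lithiation of 1,3-bis(methoxymethoxy)arenes and the Weinreb ketone synthesis. No ring is closed, and the only new tetrahedral centre (the hemiaminal carbon of 13) is transient and erased on collapse, so no stereocontrol is needed. The step needs site selectivity for C7 over C9 and over the benzylic-allylic C5 and allylic C2 methylene groups: C7 is the only position between two chelating MOM ethers, whereas C9 has the non-chelating ring ether O1 on one side, and the absence of TMEDA together with a temperature at or below 0 °C disfavours undirected deprotonation at C5 or C2. It also needs carbonyl addition to win over enolisation of 11, which is helped by adding 11 at −78 °C to a solution that holds no residual n-BuLi (7 in slight excess).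

Step 9
Reactants: 14 1-[6,8-bis(methoxymethoxy)-3-methyl-2,5-dihydro-1-benzoxepin-7-yl]-3-[3,4-bis(methoxymethoxy)phenyl]propan-1-one
Product: 15 1-(6,8-dihydroxy-3-methyl-2,5-dihydro-1-benzoxepin-7-yl)-3-(3,4-dihydroxyphenyl)propan-1-one (CNP0203471.0)
Conditions: HCl (1.25 M in MeOH), MeOH, 0 °C to rt, argon
Reagents that add atoms: none
Why: Acid-catalysed acetal solvolysis (transacetalisation to dimethoxymethane) removes all four MOM groups, the two flanking the ketone being activated by chelation, and dilute methanolic HCl at or below room temperature should leave the trisubstituted ring alkene and the allylic aryl ether untouched.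

Compound list
1 | phloroglucinol (benzene-1,3,5-triol) | Oc1cc(O)cc(O)c1 | starting material
2 | 3,5-bis(methoxymethoxy)phenol | COCOc1cc(O)cc(OCOC)c1 | intermediate
3 | 1,3-bis(methoxymethoxy)-5-(prop-2-en-1-yloxy)benzene | C=CCOc1cc(OCOC)cc(OCOC)c1 | intermediate
4 | 3,5-bis(methoxymethoxy)-6-(prop-2-en-1-yl)cyclohexa-2,4-dien-1-one (racemic, transient) | C=CCC1C(=O)C=C(OCOC)C=C1OCOC | intermediate (not isolated)
5 | 3,5-bis(methoxymethoxy)-2-(prop-2-en-1-yl)phenol | C=CCc1c(O)cc(OCOC)cc1OCOC | intermediate
6 | 1,5-bis(methoxymethoxy)-3-[(2-methylprop-2-en-1-yl)oxy]-2-(prop-2-en-1-yl)benzene | C=CCc1c(OCC(C)=C)cc(OCOC)cc1OCOC | intermediate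
7 | 6,8-bis(methoxymethoxy)-3-methyl-2,5-dihydro-1-benzoxepine | CC1=CCc2c(cc(OCOC)cc2OCOC)OC1 | intermediate
8 | 3-(3,4-dihydroxyphenyl)propanoic acid | OC(=O)CCc1ccc(O)c(O)c1 | starting material
9 | 1H-benzotriazol-1-yl 3-(3,4-dihydroxyphenyl)propanoate | O=C(CCc1ccc(O)c(O)c1)On1nnc2ccccc12 | intermediate (not isolated)
10 | 3-(3,4-dihydroxyphenyl)-N-methoxy-N-methylpropanamide | CON(C)C(=O)CCc1ccc(O)c(O)c1 | intermediate
11 | 3-[3,4-bis(methoxymethoxy)phenyl]-N-methoxy-N-methylpropanamide | CON(C)C(=O)CCc1ccc(OCOC)c(OCOC)c1 | intermediate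
12 | [6,8-bis(methoxymethoxy)-3-methyl-2,5-dihydro-1-benzoxepin-7-yl]lithium | CC1=CCc2c(cc(OCOC)c([Li])c2OCOC)OC1 | intermediate (not isolated)
13 | lithium 1-[6,8-bis(methoxymethoxy)-3-methyl-2,5-dihydro-1-benzoxepin-7-yl]-3-[3,4-bis(methoxymethoxy)phenyl]-1-[methoxy(methyl)amino]propan-1-olate (racemic, transient) | CC1=CCc2c(cc(OCOC)c(C(O[Li])(CCc3ccc(OCOC)c(OCOC)c3)N(C)OC)c2OCOC)OC1 | intermediate (not isolated)
14 | 1-[6,8-bis(methoxymethoxy)-3-methyl-2,5-dihydro-1-benzoxepin-7-yl]-3-[3,4-bis(methoxymethoxy)phenyl]propan-1-one | CC1=CCc2c(cc(OCOC)c(C(=O)CCc3ccc(OCOC)c(OCOC)c3)c2OCOC)OC1 | intermediate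
15 | 1-(6,8-dihydroxy-3-methyl-2,5-dihydro-1-benzoxepin-7-yl)-3-(3,4-dihydroxyphenyl)propan-1-one | CC1=CCc2c(cc(O)c(C(=O)CCc3ccc(O)c(O)c3)c2O)OC1 | target

Total step count: 9. Longest linear sequence: 7 steps (steps 1 to 5, 8 and 9); steps 6 and 7 make the second fragment.

Steps most likely to fail

Step 8. Metalation may go to the wrong site, either at C9 or at the doubly activated C5 methylene, where the resulting allyl anion can expel the phenoxide and open the oxepine. The hindered aryllithium may also enolise the amide instead of adding to it. The fallback fixes the regiochemistry before the ring is built and replaces deprotonation by bromine-lithium exchange. It sets out from 2 and comes back to the route at 12. Phenol 2 is silylated (i-Pr3SiCl, imidazole, DMF) to [3,5-bis(methoxymethoxy)phenoxy]tri(propan-2-yl)silane F1. Here the bulky, poorly coordinating silyl ether shields both of its neighbours, so n-BuLi (THF, 0 °C) can only metalate between the two MOM ethers, giving [2,6-bis(methoxymethoxy)-4-{[tri(propan-2-yl)silyl]oxy}phenyl]lithium F2. Quenching with 1,2-dibromo-1,1,2,2-tetrachloroethane at −78 °C gives [4-bromo-3,5-bis(methoxymethoxy)phenoxy]tri(propan-2-yl)silane F3. Desilylation with n-Bu4NF (THF, 0 °C) gives 4-bromo-3,5-bis(methoxymethoxy)phenol F4, and allylation (allyl bromide, K2CO3, acetone) gives 2-bromo-1,3-bis(methoxymethoxy)-5-(prop-2-en-1-yloxy)benzene F5. Claisen rearrangement (N,N-diethylaniline, 190 °C) then runs through 4-bromo-3,5-bis(methoxymethoxy)-6-(prop-2-en-1-yl)cyclohexa-2,4-dien-1-one F6 to 4-bromo-3,5-bis(methoxymethoxy)-2-(prop-2-en-1-yl)phenol F7, again with two equivalent ortho positions. Methallylation (3-bromo-2-methylprop-1-ene, K2CO3, DMF) gives 2-bromo-1,3-bis(methoxymethoxy)-5-[(2-methylprop-2-en-1-yl)oxy]-4-(prop-2-en-1-yl)benzene F8, and ring-closing metathesis (second-generation Grubbs catalyst, CH2Cl2, 40 °C) gives 7-bromo-6,8-bis(methoxymethoxy)-3-methyl-2,5-dihydro-1-benzoxepine F9. Treating F9 with n-BuLi in THF at −78 °C should give aryllithium 12 within minutes, faster than any deprotonation, and 12 is then combined with 11 as in step 8.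

Step 9. Protonation of the trisubstituted ring alkene may cause double-bond migration or addition of methanol, and the released methoxymethyl cation may alkylate the electron-rich ring at C9. The fallback avoids protic acid and unmasks in two stages; it sets out from 14 and comes back at 15. Me3SiOTf with 2,2'-bipyridyl (MeCN, 0 °C) exchanges each aryl MOM ether for a silyl ether, the methoxymethyl group being carried off as a pyridinium salt. This gives 3-[3,4-bis(trimethylsilyloxy)phenyl]-1-[3-methyl-6,8-bis(trimethylsilyloxy)-2,5-dihydro-1-benzoxepin-7-yl]propan-1-one F10, which water hydrolyses at near-neutral pH to 15.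

Step 6. The unprotected catechol may be O-acylated during the coupling, leading to oligoesters, and may be oxidised under the basic conditions. The fallback protects first and makes the amide from an ester; it sets out from 8 and comes back at 11. Excess MOMCl (3.3 equiv) with i-Pr2NEt in CH2Cl2 converts 8 into methoxymethyl 3-[3,4-bis(methoxymethoxy)phenyl]propanoate F11. This activated ester is aminolysed by chlorido(N-methoxy-N-methylamido)magnesium F12, generated from MeNH(OMe)·HCl and i-PrMgCl in THF at −20 °C, to give 11 directly.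

Further compounds
F1 | step 8 | [3,5-bis(methoxymethoxy)phenoxy]tri(propan-2-yl)silane | COCOc1cc(O[Si](C(C)C)(C(C)C)C(C)C)cc(OCOC)c1
F2 | step 8 | [2,6-bis(methoxymethoxy)-4-{[tri(propan-2-yl)silyl]oxy}phenyl]lithium | COCOc1cc(O[Si](C(C)C)(C(C)C)C(C)C)cc(OCOC)c1[Li]
F3 | step 8 | [4-bromo-3,5-bis(methoxymethoxy)phenoxy]tri(propan-2-yl)silane | COCOc1cc(O[Si](C(C)C)(C(C)C)C(C)C)cc(OCOC)c1Br
F4 | step 8 | 4-bromo-3,5-bis(methoxymethoxy)phenol | COCOc1cc(O)cc(OCOC)c1Br
F5 | step 8 | 2-bromo-1,3-bis(methoxymethoxy)-5-(prop-2-en-1-yloxy)benzene | C=CCOc1cc(OCOC)c(Br)c(OCOC)c1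
F6 | step 8 | 4-bromo-3,5-bis(methoxymethoxy)-6-(prop-2-en-1-yl)cyclohexa-2,4-dien-1-one | C=CCC1C(=O)C=C(OCOC)C(Br)=C1OCOC
F7 | step 8 | 4-bromo-3,5-bis(methoxymethoxy)-2-(prop-2-en-1-yl)phenol | C=CCc1c(O)cc(OCOC)c(Br)c1OCOC
F8 | step 8 | 2-bromo-1,3-bis(methoxymethoxy)-5-[(2-methylprop-2-en-1-yl)oxy]-4-(prop-2-en-1-yl)benzene | C=CCc1c(OCC(C)=C)cc(OCOC)c(Br)c1OCOC
F9 | step 8 | 7-bromo-6,8-bis(methoxymethoxy)-3-methyl-2,5-dihydro-1-benzoxepine | CC1=CCc2c(cc(OCOC)c(Br)c2OCOC)OC1
F10 | step 9 | 3-[3,4-bis(trimethylsilyloxy)phenyl]-1-[3-methyl-6,8-bis(trimethylsilyloxy)-2,5-dihydro-1-benzoxepin-7-yl]propan-1-one | CC1=CCc2c(cc(O[Si](C)(C)C)c(C(=O)CCc3ccc(O[Si](C)(C)C)c(O[Si](C)(C)C)c3)c2O[Si](C)(C)C)OC1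
F11 | step 6 | methoxymethyl 3-[3,4-bis(methoxymethoxy)phenyl]propanoate | COCOC(=O)CCc1ccc(OCOC)c(OCOC)c1
F12 | step 6 | chlorido(N-methoxy-N-methylamido)magnesium | CON(C)[Mg]Cl
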